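Ash, charged with 1 M of substrate, was the flask I had to judge at 10 min; alder, charged with 2 M, had been run earlier.

| flask | substrate | remark | time |
|---|---|---|---|
| ash | 1 M | the very flask that is asked about, followed so far |  |
| alder | 2 M | run made earlier |  |
| flask | 1.0 M |  | 10 min |

ash run (percent of the substrate charged)

| time / s | target / % | isomer of the product / % | substrate / % |
|---|---|---|---|
| 10.0 | 45 | 13 | 24 |
| 15.0 | 50 | 14 | 18 |
| 25.0 | 51 | 18 | 17 |
| 40.0 | 50 | 15 | 13 |
| 80.0 | 51 | 18 | 14 |

alder run (percent of the substrate charged)

| time / min | target / % | isomer of the product / % | substrate / % |
|---|---|---|---|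
| 0.500 | 64 | 7 | 11 |
| 1.00 | 73 | 8 | 9 |
| 1.50 | 71 | 9 | 7 |
| 2.50 | 75 | 8 | 5 |
| 4.00 | 77 | 10 | 8 |
| 8.00 | 76 | 10 | 3 |

(each reading ± 1.5 percentage points)

- the earlier runs were read with a standard deviation of 1.5 percentage points
- a reading or a percentage of target counts all its forms, free or not
- the reaction counts as stopped when no species that holds the substrate changes by six tenths of a point or more over the second half of the time

* the state of affairs at 10 min: stopped, and by what, or still going (forward and back rates have come level / all of the substrate has reacted / it is still moving)
* the target standing at 10 min, as a percentage of the substrate charged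
* the isomer of the product standing at 10 min, as a percentage of the substrate charged
* amount of target if the flask were left three thousand times as long, in percent of the substrate charged

I read ash as flat from 25.0 s and alder as flat from 2.50 min, with substrate still standing at the last readings (14 % and 3 %), so I took each for an equilibrium, under thermodynamic control. Alder's last reading gave H, the molarity of the charge not standing as target once a flask is level, as 0.480 M. Ash's last reading gave 0.490 M, though alder's charge was twice as large. So I reckoned target as a share of the charge c as 1 − H/c, which for ash meant 52.0 %.

The forecast said forward and back rates have come level, with target 51 % (49 % to 53.5 %), isomer of the product 18 % (15.5 % to 20 %) and 51 % (46 % to 54 %) after the long wait, on the ground that “the absolute concentrations line up”. My figure stood higher than its target.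

Ash gave forward and back rates have come level, with target 53.0 %, isomer of the product 16.6 % and 53.0 % after the long wait, inside the forecast's ranges, and H there came to 0.470 M.

    substrate ⇌ target (K = 3.60, k = 0.110 s⁻¹)
    target ⇌ isomer of the product (K = 0.320, k = 0.0450 s⁻¹)
    isomer of the product ⇌ substrate (k = 0.0240 s⁻¹)
    substrate ⇌ dormant form (K = 1.10, k = 0.0380 s⁻¹)
    crystals ⇌ target, rate k5*(cs5 - [target]) while solid is left; crystals form when [target] > cs5 (solubility = 0.520 M, k = 9.90 s⁻¹)

The forecast's range for target ended 0.50 percentage points above ash's 53.0 %, and at a charge of 1.12 M, the nearest above ash at which target's answer has moved by 5 points, that answer lay outside the range. Put to a neighbour charged with 2.5 M, H gave target as 80.8 % of that charge, and that neighbour held 81.2 %, crystals counted.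

All runs are simulated for an exercise; the scatter is artificial.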